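The route cuts ring C of the flavone at C4a–C4 and O1–C2. Ring A is brought in as unprotected phloroglucinol, whose three ring CH carbons and three hydroxyls are equivalent by symmetry. Acylation at any carbon, followed by closure through either neighbouring oxygen, therefore gives the same 5,7-dihydroxychromen-4-one, with C5–OH and C7–OH left free. One acid-free thermal condensation with the B-ring aroylacetate builds the pyranone in a single operation. The precursor is the ethyl β-keto ester of the 5-prenylated protocatechuoyl unit, with both catechol oxygens capped as triisopropylsilyl ethers. These are chosen to resist silyl transfer and alcoholysis in the melt and to be removable with buffered fluoride.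

Key step: step 5

Remark: uralenin has no stereocentre and is achiral, so no stereocontrol is required. The only stereocentres that appear on the way (C3 of 6, C2 of 11) are racemic and are destroyed again.

Step 1
Reactants: 1 3-bromo-4,5-dihydroxybenzaldehyde
Product: 2 3-bromo-4,5-bis(triisopropylsilyloxy)benzaldehyde
Conditions: TIPSOTf (2.4 equiv), 2,6-lutidine (3 equiv), CH2Cl2, 0 °C → rt
Reagents that add atoms: triisopropylsilyl trifluoromethanesulfonate, CC(C)[Si](OS(=O)(=O)C(F)(F)F)(C(C)C)C(C)C
Why: O-silylation of phenols with a silyl triflate and a hindered pyridine base should cap both catechol oxygens, including the crowded O4 next to bromine, while the non-enolisable aldehyde is left alone.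

Step 2
Reactants: 2 3-bromo-4,5-bis(triisopropylsilyloxy)benzaldehyde; 3 tributyl(3-methylbut-2-enyl)stannane
Product: 4 3-(3-methylbut-2-enyl)-4,5-bis(triisopropylsilyloxy)benzaldehyde
Conditions: 3 (1.5 equiv), Pd(PPh3)4 (5 mol %), degassed DMF, 100 °C
Reagents that add atoms: none
Why: Stille cross-coupling of an aryl bromide with an allylic stannane runs under neutral conditions that tolerate the aldehyde and the aryl silyl ethers, and reductive elimination at the less hindered primary terminus of the allylpalladium intermediate should give the linear prenyl group.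

Step 3
Reactants: 4 3-(3-methylbut-2-enyl)-4,5-bis(triisopropylsilyloxy)benzaldehyde; 5 ethyl acetate
Product: 6 ethyl 3-hydroxy-3-[3-(3-methylbut-2-enyl)-4,5-bis(triisopropylsilyloxy)phenyl]propanoate (racemic)
Conditions: LDA (1.2 equiv), 5 (1.2 equiv), THF, −78 °C; then 4; AcOH quench at −78 °C
Reagents that add atoms: none
Why: Aldol addition of the preformed lithium enolate of ethyl acetate to a non-enolisable aryl aldehyde is fast at −78 °C, and the new carbinol centre is formed as a racemate that is removed by oxidation in the next step.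

Step 4
Reactants: 6 ethyl 3-hydroxy-3-[3-(3-methylbut-2-enyl)-4,5-bis(triisopropylsilyloxy)phenyl]propanoate
Product: 7 ethyl 3-[3-(3-methylbut-2-enyl)-4,5-bis(triisopropylsilyloxy)phenyl]-3-oxopropanoate
Conditions: Dess–Martin periodinane (1.2 equiv), CH2Cl2, 0 °C → rt
Reagents that add atoms: none
Why: Dess–Martin oxidation of a secondary benzylic β-hydroxy ester to the β-keto ester is near-neutral and should not touch the trisubstituted alkene or the aryl silyl ethers, provided the oxidant is kept close to one equivalent.

Step 5
Reactants: 7 ethyl 3-[3-(3-methylbut-2-enyl)-4,5-bis(triisopropylsilyloxy)phenyl]-3-oxopropanoate; 8 phloroglucinol (anhydrous)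
Product: 12 3',4'-bis-O-(triisopropylsilyl)uralenin, via aroylketene 9 (not isolated), via diketone 10 (not isolated), via hemiketal 11 (not isolated)
Conditions: 8 (1.5 equiv), neat melt, 240 °C, N2 stream, EtOH/H2O distilled off
Reagents that add atoms: none
Why: In the melt the β-keto ester expels ethanol to give aroylketene 9, whose ketene carbon is attacked by a ring carbon of the triphenol to form C4a–C4 (diketone 10); the hydroxyl ortho to the new acyl group then adds to the aryl ketone in a 6-exo-trig closure to hemiketal 11, and loss of water forms O1–C2 as part of the aromatic pyranone. The closest known reaction is the Mentzer pyrone synthesis, the acid-free thermal condensation of phloroglucinol with ethyl aroylacetates to 5,7-dihydroxyflavones. No stereocentre remains, since the only sp3 centre formed, C2 of 11, is lost on dehydration. The selectivity needed is chromone over 4-arylcoumarin: without acid the ester carbon (as the ketene), not the ketone carbon, is the electrophile towards the ring carbon, so the aryl group ends up at C2. Site selectivity on ring A does not arise because the three CH carbons and three hydroxyls of 8 are symmetry-equivalent, and a modest excess of 8 should suppress a second annulation. The triisopropylsilyl ethers should resist silyl transfer to the free phenols and alcoholysis by the ethanol released, so O4' stays capped and cannot add to the prenyl double bond.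

Step 6
Reactants: 12 3',4'-bis-O-(triisopropylsilyl)uralenin
Product: 13 uralenin
Conditions: TBAF/AcOH (1:1, 3 equiv), THF, 0 °C → rt, Ar
Reagents that add atoms: none
Why: Buffered fluoride desilylation cleaves the aryl Si–O bonds readily, and the acetic acid buffer keeps the catechol protonated, so neither air oxidation of a catecholate nor acid-promoted chroman closure of the prenyl group should intervene.

Compound list
1 | 3-bromo-4,5-dihydroxybenzaldehyde | O=Cc1cc(O)c(O)c(Br)c1 | starting material
2 | 3-bromo-4,5-bis(triisopropylsilyloxy)benzaldehyde | O=Cc1cc(O[Si](C(C)C)(C(C)C)C(C)C)c(O[Si](C(C)C)(C(C)C)C(C)C)c(Br)c1 | intermediate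
3 | tributyl(3-methylbut-2-enyl)stannane | CCCC[Sn](CCCC)(CCCC)CC=C(C)C | starting material
4 | 3-(3-methylbut-2-enyl)-4,5-bis(triisopropylsilyloxy)benzaldehyde | O=Cc1cc(O[Si](C(C)C)(C(C)C)C(C)C)c(O[Si](C(C)C)(C(C)C)C(C)C)c(CC=C(C)C)c1 | intermediate
5 | ethyl acetate | CCOC(C)=O | starting material
6 | ethyl 3-hydroxy-3-[3-(3-methylbut-2-enyl)-4,5-bis(triisopropylsilyloxy)phenyl]propanoate (racemic) | CCOC(=O)CC(O)c1cc(CC=C(C)C)c(O[Si](C(C)C)(C(C)C)C(C)C)c(O[Si](C(C)C)(C(C)C)C(C)C)c1 | intermediate
7 | ethyl 3-[3-(3-methylbut-2-enyl)-4,5-bis(triisopropylsilyloxy)phenyl]-3-oxopropanoate | CCOC(=O)CC(=O)c1cc(CC=C(C)C)c(O[Si](C(C)C)(C(C)C)C(C)C)c(O[Si](C(C)C)(C(C)C)C(C)C)c1 | intermediate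
8 | phloroglucinol (benzene-1,3,5-triol) | Oc1cc(O)cc(O)c1 | starting material
9 | aroylketene, 3-[3-(3-methylbut-2-enyl)-4,5-bis(triisopropylsilyloxy)phenyl]-3-oxoprop-1-en-1-one (not isolated) | O=C=CC(=O)c1cc(CC=C(C)C)c(O[Si](C(C)C)(C(C)C)C(C)C)c(O[Si](C(C)C)(C(C)C)C(C)C)c1 | intermediate
10 | diketone, 1-[3-(3-methylbut-2-enyl)-4,5-bis(triisopropylsilyloxy)phenyl]-3-(2,4,6-trihydroxyphenyl)propane-1,3-dione (not isolated) | O=C(CC(=O)c1c(O)cc(O)cc1O)c1cc(CC=C(C)C)c(O[Si](C(C)C)(C(C)C)C(C)C)c(O[Si](C(C)C)(C(C)C)C(C)C)c1 | intermediate
11 | hemiketal, 2,5,7-trihydroxy-2-[3-(3-methylbut-2-enyl)-4,5-bis(triisopropylsilyloxy)phenyl]chroman-4-one (racemic, not isolated) | O=C1CC(O)(c2cc(CC=C(C)C)c(O[Si](C(C)C)(C(C)C)C(C)C)c(O[Si](C(C)C)(C(C)C)C(C)C)c2)Oc2cc(O)cc(O)c21 | intermediate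
12 | 3',4'-bis-O-(triisopropylsilyl)uralenin, 5,7-dihydroxy-2-[3-(3-methylbut-2-enyl)-4,5-bis(triisopropylsilyloxy)phenyl]chromen-4-one | CC(C)=CCc1cc(-c2cc(=O)c3c(O)cc(O)cc3o2)cc(O[Si](C(C)C)(C(C)C)C(C)C)c1O[Si](C(C)C)(C(C)C)C(C)C | intermediate
13 | uralenin, 2-[3,4-dihydroxy-5-(3-methylbut-2-enyl)phenyl]-5,7-dihydroxychromen-4-one (achiral) | CC(C)=CCc1cc(-c2cc(=O)c3c(O)cc(O)cc3o2)cc(O)c1O | target

Total step count: 6
Longest linear sequence: 6 steps (1 → 2 → 4 → 6 → 7 → 12 → 13)

Steps most likely to fail

Step 5. The side chain may not survive the melt: a silyl group could migrate or be lost from O4', after which the freed phenol would add to the prenyl double bond (chroman closure), or the aroylketene could undergo ene or cycloaddition reactions with the trisubstituted alkene. The fallback moves the prenylation behind the ring closure, so that no alkene is present at high temperature. It sets out from bromo aldehyde 2. Aldol addition of lithiated ethyl acetate (LDA, THF, −78 °C) would give ethyl 3-[3-bromo-4,5-bis(triisopropylsilyloxy)phenyl]-3-hydroxypropanoate F1. Dess–Martin oxidation would give ethyl 3-[3-bromo-4,5-bis(triisopropylsilyloxy)phenyl]-3-oxopropanoate F2. The same thermal condensation with 8 would give 2-[3-bromo-4,5-bis(triisopropylsilyloxy)phenyl]-5,7-dihydroxychromen-4-one F3. Stille coupling of F3 with stannane 3 (Pd(PPh3)4, DMF, 100 °C) would then rejoin the route at 12.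

Step 2. Allylic transposition during transmetalation or reductive elimination could deliver the 1,1-dimethylallyl isomer alongside the prenyl compound, and protodestannylation could consume the stannane. The fallback assembles the side chain in two operations in which transposition cannot matter. It sets out from 2. Stille coupling with allyltributylstannane (Pd(PPh3)4, DMF, 100 °C) would give 3-(prop-2-enyl)-4,5-bis(triisopropylsilyloxy)benzaldehyde F4. Olefin cross-metathesis of F4 with excess 2-methyl-2-butene (Grubbs second-generation catalyst, CH2Cl2, 40 °C) would then convert the allyl into the prenyl group and rejoin the route at 4.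

Step 4. The oxidation could run on at the activated methylene of the product to the 2,3-dioxo ester, or retro-aldol cleavage of 6 could return aldehyde 4. The fallback bypasses the alcohol altogether. It sets out from aldehyde 4, which would be homologated directly with ethyl diazoacetate and catalytic SnCl2 in CH2Cl2 at rt (Roskamp reaction, formal insertion into the aldehyde C–H bond with hydride shift), rejoining the route at 7 with no new intermediate.

Further compounds
F1 | step 5 | ethyl 3-[3-bromo-4,5-bis(triisopropylsilyloxy)phenyl]-3-hydroxypropanoate (racemic) | CCOC(=O)CC(O)c1cc(Br)c(O[Si](C(C)C)(C(C)C)C(C)C)c(O[Si](C(C)C)(C(C)C)C(C)C)c1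
F2 | step 5 | ethyl 3-[3-bromo-4,5-bis(triisopropylsilyloxy)phenyl]-3-oxopropanoate | CCOC(=O)CC(=O)c1cc(Br)c(O[Si](C(C)C)(C(C)C)C(C)C)c(O[Si](C(C)C)(C(C)C)C(C)C)c1
F3 | step 5 | 2-[3-bromo-4,5-bis(triisopropylsilyloxy)phenyl]-5,7-dihydroxychromen-4-one | O=c1cc(-c2cc(Br)c(O[Si](C(C)C)(C(C)C)C(C)C)c(O[Si](C(C)C)(C(C)C)C(C)C)c2)oc2cc(O)cc(O)c12
F4 | step 2 | 3-(prop-2-enyl)-4,5-bis(triisopropylsilyloxy)benzaldehyde | O=Cc1cc(O[Si](C(C)C)(C(C)C)C(C)C)c(O[Si](C(C)C)(C(C)C)C(C)C)c(CC=C)c1
F0 | step 4 | none | none
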